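**Plan** (longipinane numbering: C1 ketone, C2, C3 CHMe, C4 and C11 bridgehead CH, C5 cyclobutane CH, C6 quaternary carbon with CH3 and C14H2O, C7, C8, C9 CH–O, C10 quaternary cyclobutane carbon)
1. End game in reverse: both angelates and the C1 ketone go back to a 9,14-diol with C1 as a silyl ether; O-9 and C14, which are 1,5-related and cis across the seven-membered ring, are tied into a δ-lactone (temporary ring); H-5 is traced back to a tertiary alcohol.
2. The seven-membered ring (C4–C10) is cut at C5–C6: an aldol bond between the lactone α-carbon C6 and a cyclobutanone carbonyl C5, which cannot enolise because both its α-carbons (C4, C11) are bridgeheads of the bicyclo[3.1.1]heptane.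
3. The lactone is cut at C6=C7 (metathesis), at its ester C–O bond and at C8–C9 (allylation of a C9 aldehyde).
4. Cyclobutane and six-membered ring are cut together across C5–C11 and C4–C10 ([2+2] of a keteniminium ion with an (E)-trisubstituted alkene); the chain is cut at C1–C11 into a five-carbon acid chloride and a four-carbon iodoalkene.
5. Forward order: acyclic chain, cyclobutane plus six-membered ring in one step, lactone, seven-membered carbocycle last, then deoxygenation at C5, lactone opening, acylation, oxidation at C1.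
6. Stereochemistry: C3 from methyl hydrogen (R)-3-methylglutarate; temporary C1 carbinol by oxazaborolidine reduction; C4, C10, C11 in the cycloaddition (steered by C3 and C1, alkene geometry places CH3 and CH2O on C10); C9 by reagent-controlled allylboration; C6 relayed from C9 through the lactone in the key step; C5 fixed by the ring.

Key step: step 14

Remark: both esters are read as angelates, (Z)-2-methylbut-2-enoates; methyl hydrogen (R)-3-methylglutarate is taken as a purchasable building block (it is also available by desymmetrising methanolysis of 3-methylglutaric anhydride).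

Step 1
Reactants: 1 prop-2-yn-1-ol
Product: 3 (E)-3-iodo-2-methylprop-2-en-1-ol, via alkenylalane 2 (not isolated)
Conditions: Me3Al, Cp2ZrCl2 (cat.), CH2Cl2, 0 °C to rt; then I2, THF, −30 to 0 °C
Reagents that add atoms: trimethylaluminium C[Al](C)C; iodine [I][I]
Why: Zirconium-catalysed syn-carboalumination of the terminal alkyne (Negishi carboalumination) places CH3 on the internal carbon and aluminium on the terminus, and iodinolysis with retention should give only the (E)-iodoalkene.

Step 2
Reactants: 3 (E)-3-iodo-2-methylprop-2-en-1-ol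
Product: 4 (E)-tert-butyl[(3-iodo-2-methylprop-2-en-1-yl)oxy]dimethylsilane
Conditions: TBSCl, imidazole, CH2Cl2, 0 °C to rt
Reagents that add atoms: tert-butyldimethylsilyl chloride CC(C)(C)[Si](C)(C)Cl
Why: Standard silylation of a primary alcohol.

Step 3
Reactants: 5 methyl hydrogen (R)-3-methylglutarate
Product: 6 methyl (S)-5-chloro-3-methyl-5-oxopentanoate
Conditions: (COCl)2, DMF (cat.), CH2Cl2, 0 °C to rt; concentrate
Reagents that add atoms: oxalyl chloride ClC(=O)C(Cl)=O
Why: Acid chloride formation through a Vilsmeier-type chloroiminium intermediate; the methyl ester and the stereocentre are untouched (the descriptor changes only by priority).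

Step 4
Reactants: 4 (E)-tert-butyl[(3-iodo-2-methylprop-2-en-1-yl)oxy]dimethylsilane; 6 methyl (S)-5-chloro-3-methyl-5-oxopentanoate
Product: 9 methyl (R,E)-8-(tert-butyldimethylsilyloxy)-3,7-dimethyl-5-oxooct-6-enoate, via alkenyllithium 7 (not isolated), via alkenylzinc chloride 8 (not isolated)
Conditions: 4, t-BuLi (2 equiv), Et2O, −78 °C; ZnCl2, THF, −78 to 0 °C; then 6, Pd(PPh3)4 (5 mol %), 0 °C to rt
Reagents that add atoms: none
Why: Iodine–lithium exchange and transmetalation to zinc keep the E geometry, and the palladium-catalysed acylation of the alkenylzinc (Negishi acyl coupling) should stop at the enone and spare the methyl ester.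

Step 5
Reactants: 9 methyl (R,E)-8-(tert-butyldimethylsilyloxy)-3,7-dimethyl-5-oxooct-6-enoate
Product: 10 methyl (3R,5S,E)-8-(tert-butyldimethylsilyloxy)-5-hydroxy-3,7-dimethyloct-6-enoate
Conditions: (R)-2-methyl-CBS-oxazaborolidine (0.2 equiv), BH3·SMe2, THF, −30 °C; MeOH
Reagents that add atoms: none
Why: Corey–Bakshi–Shibata reduction in which the alkenyl group acts as the large substituent, so the (R)-oxazaborolidine should deliver hydride 1,2 to give the (5S)-allylic alcohol under reagent control.

Step 6
Reactants: 10 methyl (3R,5S,E)-8-(tert-butyldimethylsilyloxy)-5-hydroxy-3,7-dimethyloct-6-enoate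
Product: 11 methyl (3R,5S,E)-8-(tert-butyldimethylsilyloxy)-3,7-dimethyl-5-(triisopropylsilyloxy)oct-6-enoate
Conditions: TIPSOTf, 2,6-lutidine, CH2Cl2, −78 to 0 °C
Reagents that add atoms: triisopropylsilyl triflate CC(C)[Si](C(C)C)(C(C)C)OS(=O)(=O)C(F)(F)F
Why: Silylation of the secondary allylic alcohol with the triflate blocks lactonisation and gives a group that survives later removal of the primary TBS ether.

Step 7
Reactants: 11 methyl (3R,5S,E)-8-(tert-butyldimethylsilyloxy)-3,7-dimethyl-5-(triisopropylsilyloxy)oct-6-enoate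
Product: 12 (3R,5S,E)-8-(tert-butyldimethylsilyloxy)-3,7-dimethyl-1-(pyrrolidin-1-yl)-5-(triisopropylsilyloxy)oct-6-en-1-one
Conditions: Me3Al, pyrrolidine, toluene, 0 to 40 °C
Reagents that add atoms: pyrrolidine C1CCNC1
Why: Aminolysis of the methyl ester by the aluminium amide formed in the flask (Weinreb amidation) gives the tertiary amide needed for keteniminium formation.

Step 8
Reactants: 12 (3R,5S,E)-8-(tert-butyldimethylsilyloxy)-3,7-dimethyl-1-(pyrrolidin-1-yl)-5-(triisopropylsilyloxy)oct-6-en-1-one
Product: 15 (1R,2S,4R,5R,7R)-7-[(tert-butyldimethylsilyloxy)methyl]-4,7-dimethyl-2-(triisopropylsilyloxy)bicyclo[3.1.1]heptan-6-one, via keteniminium triflate 13 (not isolated), via cyclobutaniminium triflate 14 (not isolated)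
Conditions: Tf2O, 2,4,6-collidine, ClCH2CH2Cl, 0 to 80 °C; then aq. NaHCO3, rt
Reagents that add atoms: water O
Why: O-triflation and deprotonation give a keteniminium ion whose central carbon attacks the less substituted alkene carbon and whose α-carbon closes onto the tertiary centre (intramolecular keteniminium–alkene [2+2], bridged mode), transferring the E geometry so that CH3 on C10 ends syn and CH2OTBS anti to the three-carbon bridge, while the C3 methyl and the silyloxy group turn away from the alkene methyl (1,3-allylic strain), end on the face of the carbonyl bridge and so fix C4, C10 and C11.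

Step 9
Reactants: 15 (1R,2S,4R,5R,7R)-7-[(tert-butyldimethylsilyloxy)methyl]-4,7-dimethyl-2-(triisopropylsilyloxy)bicyclo[3.1.1]heptan-6-one
Product: 16 (1R,2S,4R,5R,7R)-7-(hydroxymethyl)-4,7-dimethyl-2-(triisopropylsilyloxy)bicyclo[3.1.1]heptan-6-one
Conditions: HF·pyridine, pyridine, THF, 0 °C
Reagents that add atoms: none
Why: Buffered HF·pyridine should cleave the primary TBS ether far faster than the hindered secondary TIPS ether.

Step 10
Reactants: 16 (1R,2S,4R,5R,7R)-7-(hydroxymethyl)-4,7-dimethyl-2-(triisopropylsilyloxy)bicyclo[3.1.1]heptan-6-one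
Product: 17 (1R,2S,4R,5R,7R)-4,7-dimethyl-6-oxo-2-(triisopropylsilyloxy)bicyclo[3.1.1]heptane-7-carbaldehyde
Conditions: Dess–Martin periodinane, NaHCO3, CH2Cl2, rt
Reagents that add atoms: none
Why: Dess–Martin oxidation of the neopentyl alcohol gives a non-enolisable aldehyde without touching the cyclobutanone.

Step 11
Reactants: 17 (1R,2S,4R,5R,7R)-4,7-dimethyl-6-oxo-2-(triisopropylsilyloxy)bicyclo[3.1.1]heptane-7-carbaldehyde
Product: 19 (1R,2S,4R,5R,7R)-7-[(R)-1-hydroxybut-3-en-1-yl]-4,7-dimethyl-2-(triisopropylsilyloxy)bicyclo[3.1.1]heptan-6-one, via borinate ester 18 (not isolated)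
Conditions: B-allylbis(isopinocampheyl)borane (enantiomer made from (−)-α-pinene), Et2O, −78 °C; then ethanolamine, rt
Reagents that add atoms: B-allylbis(isopinocampheyl)borane C=CCB([C@H]1C[C@H]2C[C@@H]([C@@H]1C)C2(C)C)[C@H]1C[C@H]2C[C@@H]([C@@H]1C)C2(C)C
Why: Brown allylboration through a chair transition state sets C9 as R under reagent control (the aldehyde reacts far faster than the hindered ketone at −78 °C), and the ethanolamine work-up avoids the peroxide that would cause Baeyer–Villiger oxidation of the cyclobutanone.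

Step 12
Reactants: 19 (1R,2S,4R,5R,7R)-7-[(R)-1-hydroxybut-3-en-1-yl]-4,7-dimethyl-2-(triisopropylsilyloxy)bicyclo[3.1.1]heptan-6-one
Product: 20 methacrylate ester of 19 at the C9 hydroxyl
Conditions: methacryloyl chloride, Et3N, DMAP (cat.), CH2Cl2, 0 °C to rt
Reagents that add atoms: methacryloyl chloride C=C(C)C(Cl)=O
Why: DMAP-catalysed acylation of the secondary alcohol installs the second alkene for metathesis, the C6 methyl and the carbonyl carbon that becomes C14.

Step 13
Reactants: 20 methacrylate ester of 19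
Product: 21 (R)-6-[(1R,2S,4R,5R,7R)-4,7-dimethyl-6-oxo-2-(triisopropylsilyloxy)bicyclo[3.1.1]heptan-7-yl]-3-methyl-5,6-dihydro-2H-pyran-2-one
Conditions: second-generation Grubbs catalyst (5–10 mol %), toluene, 80 °C, high dilution
Reagents that add atoms: none
Why: Ring-closing metathesis between the terminal alkene and the methacrylate forms the α-methyl-α,β-unsaturated δ-lactone (C6=C7) with loss of ethene.

Step 14
Reactants: 21 (R)-6-[(1R,2S,4R,5R,7R)-4,7-dimethyl-6-oxo-2-(triisopropylsilyloxy)bicyclo[3.1.1]heptan-7-yl]-3-methyl-5,6-dihydro-2H-pyran-2-one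
Product: 23 (1S)-5-hydroxy-1-(triisopropylsilyloxy)longipinan-14,9-olide (C14 carbonyl on C6 lactonised to O-9; tertiary OH on C5), via copper enolate 22 (not isolated)
Conditions: [(Ph3P)CuH]6 (0.4 equiv), toluene/THF, −40 to 0 °C; aq. NH4Cl
Reagents that add atoms: none
Why: Hydride transfer from the copper hydride to C7, the β-carbon of the unsaturated lactone, gives a monovalent copper enolate at C6 that adds to the cyclobutanone carbonyl C5. The closest known reaction type is the reductive aldol cyclisation of keto-enoates with [(Ph3P)CuH]6, used for five- and six-membered rings. The seven-membered carbocycle closes in the 7-(enolexo)-exo-trig mode and the product is a lactone-bridged cage. C6 is controlled by the tether: the enolate carbon sits in the six-membered lactone whose C9 carries the bicycle, so only the face that leaves the lactone carbonyl cis to O-9 can reach C5, and the C9 configuration from step 11 is relayed to the quaternary centre; C5 can only be attacked from the face anti to the three-carbon bridge, where the lactone hangs from C10, so its OH ends syn. The step needs conjugate reduction ahead of 1,2-reduction of the strained ketone and aldol addition ahead of simple protonation: the soft copper hydride prefers the enoate, the cyclobutanone cannot enolise because C4 and C11 are bridgeheads, the C1 oxygen is masked as a silyl ether, and release of strain at the four-membered-ring carbonyl together with chelation in the copper aldolate should hold the adduct.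

Step 15
Reactants: 23 (1S)-5-hydroxy-1-(triisopropylsilyloxy)longipinan-14,9-olide
Product: 24 methyl oxalate of 23 at the C5 hydroxyl
Conditions: ClC(O)CO2Me, DMAP, Et3N, CH2Cl2, 0 °C to rt
Reagents that add atoms: methyl chlorooxoacetate COC(=O)C(Cl)=O
Why: DMAP-catalysed acylation with the small, very reactive chloro-oxoacetate should convert even this hindered tertiary alcohol into the oxalate needed for radical C–O cleavage, without a base strong enough to trigger retro-aldol opening.

Step 16
Reactants: 24 methyl oxalate of 23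
Product: 25 (1S)-1-(triisopropylsilyloxy)longipinan-14,9-olide
Conditions: Bu3SnH, AIBN, (PhSe)2 (cat.), toluene, 100 °C
Reagents that add atoms: none
Why: Tin-radical addition to the oxalate and β-scission give the C5 cyclobutyl radical (Barton–McCombie-type deoxygenation of a tertiary oxalate), which can take hydrogen only on its open face because C6 is held on the other face by the ring, so C5 forms with the required configuration, and the selenol made from (PhSe)2 speeds hydrogen transfer ahead of ring opening.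

Step 17
Reactants: 25 (1S)-1-(triisopropylsilyloxy)longipinan-14,9-olide
Product: 26 (1S)-1-(triisopropylsilyloxy)longipinane-9,14-diol
Conditions: LiAlH4, THF, 0 °C to rt; Fieser work-up
Reagents that add atoms: none
Why: LiAlH4 reduction opens the lactone to the 9,14-diol, turning the tether into the two oxygen functions with the C14 carbonyl becoming the CH2OH group on C6.

Step 18
Reactants: 26 (1S)-1-(triisopropylsilyloxy)longipinane-9,14-diol
Product: 27 9,14-di-O-angeloyl derivative of 26
Conditions: LiN(SiMe3)2 (2.1 equiv), THF, −78 °C; angelic anhydride, −78 to 0 °C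
Reagents that add atoms: angelic anhydride C/C=C(/C)C(=O)OC(=O)/C(C)=C\C
Why: Acylation of the lithium dialkoxide with angelic anhydride at low temperature should esterify both hindered alcohols quickly enough to avoid isomerisation of the (Z)-2-methylbut-2-enoate to the tiglate.

Step 19
Reactants: 27 9,14-di-O-angeloyl derivative of 26
Product: 28 (1S)-9,14-bis(angeloyloxy)longipinan-1-ol
Conditions: HF·pyridine (excess), THF, rt to 40 °C
Reagents that add atoms: none
Why: Fluoride cleavage of the silyl ether frees the C1 alcohol under conditions that leave the two unsaturated esters alone.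

Step 20
Reactants: 28 (1S)-9,14-bis(angeloyloxy)longipinan-1-ol
Product: 29 target, 9,14-bis(angeloyloxy)longipinan-1-one (CNP0276938.1)
Conditions: Dess–Martin periodinane, NaHCO3, CH2Cl2, rt
Reagents that add atoms: none
Why: Dess–Martin oxidation gives the C1 ketone under neutral conditions, and the adjacent C11 is a bridgehead that cannot epimerise.

**Compound list**
1 | prop-2-yn-1-ol | C#CCO | starting material
2 | (E)-alkenylalane from carboalumination of 1 (O-aluminated) | C[Al](C)/C=C(\C)CO[Al](C)C | intermediate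
3 | (E)-3-iodo-2-methylprop-2-en-1-ol | I/C=C(\C)CO | intermediate
4 | (E)-tert-butyl[(3-iodo-2-methylprop-2-en-1-yl)oxy]dimethylsilane | I/C=C(\C)CO[Si](C)(C)C(C)(C)C | intermediate
5 | methyl hydrogen (R)-3-methylglutarate | COC(=O)C[C@H](C)CC(=O)O | starting material
6 | methyl (S)-5-chloro-3-methyl-5-oxopentanoate | COC(=O)C[C@H](C)CC(=O)Cl | intermediate
7 | (E)-alkenyllithium from 4 | [Li]/C=C(\C)CO[Si](C)(C)C(C)(C)C | intermediate
8 | (E)-alkenylzinc chloride from 4 | Cl[Zn]/C=C(\C)CO[Si](C)(C)C(C)(C)C | intermediate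
9 | methyl (R,E)-8-(tert-butyldimethylsilyloxy)-3,7-dimethyl-5-oxooct-6-enoate | COC(=O)C[C@H](C)CC(=O)/C=C(\C)CO[Si](C)(C)C(C)(C)C | intermediate
10 | methyl (3R,5S,E)-8-(tert-butyldimethylsilyloxy)-5-hydroxy-3,7-dimethyloct-6-enoate | COC(=O)C[C@H](C)C[C@H](O)/C=C(\C)CO[Si](C)(C)C(C)(C)C | intermediate
11 | methyl (3R,5S,E)-8-(tert-butyldimethylsilyloxy)-3,7-dimethyl-5-(triisopropylsilyloxy)oct-6-enoate | COC(=O)C[C@H](C)C[C@H](O[Si](C(C)C)(C(C)C)C(C)C)/C=C(\C)CO[Si](C)(C)C(C)(C)C | intermediate
12 | (3R,5S,E)-8-(tert-butyldimethylsilyloxy)-3,7-dimethyl-1-(pyrrolidin-1-yl)-5-(triisopropylsilyloxy)oct-6-en-1-one | O=C(C[C@H](C)C[C@H](O[Si](C(C)C)(C(C)C)C(C)C)/C=C(\C)CO[Si](C)(C)C(C)(C)C)N1CCCC1 | intermediate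
13 | keteniminium triflate from 12 | [O-]S(=O)(=O)C(F)(F)F.C1CC[N+](C1)=C=C[C@H](C)C[C@H](O[Si](C(C)C)(C(C)C)C(C)C)/C=C(\C)CO[Si](C)(C)C(C)(C)C | intermediate
14 | cyclobutaniminium triflate (pyrrolidinium ylidene of 15) | CC(C)(C)[Si](C)(C)OC[C@]1(C)[C@@H]2C(=[N+]3CCCC3)[C@H]1[C@@H](O[Si](C(C)C)(C(C)C)C(C)C)C[C@H]2C.[O-]S(=O)(=O)C(F)(F)F | intermediate
15 | (1R,2S,4R,5R,7R)-7-[(tert-butyldimethylsilyloxy)methyl]-4,7-dimethyl-2-(triisopropylsilyloxy)bicyclo[3.1.1]heptan-6-one (7-CH3 syn to the C2–C4 bridge; 2-OTIPS and 4-CH3 on the face of the carbonyl bridge) | CC(C)(C)[Si](C)(C)OC[C@]1(C)[C@@H]2C(=O)[C@H]1[C@@H](O[Si](C(C)C)(C(C)C)C(C)C)C[C@H]2C | intermediate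
16 | (1R,2S,4R,5R,7R)-7-(hydroxymethyl)-4,7-dimethyl-2-(triisopropylsilyloxy)bicyclo[3.1.1]heptan-6-one | OC[C@]1(C)[C@@H]2C(=O)[C@H]1[C@@H](O[Si](C(C)C)(C(C)C)C(C)C)C[C@H]2C | intermediate
17 | (1R,2S,4R,5R,7R)-4,7-dimethyl-6-oxo-2-(triisopropylsilyloxy)bicyclo[3.1.1]heptane-7-carbaldehyde | O=C[C@]1(C)[C@@H]2C(=O)[C@H]1[C@@H](O[Si](C(C)C)(C(C)C)C(C)C)C[C@H]2C | intermediate
18 | bis(isopinocampheyl)borinate ester of 19 | C=CC[C@@H](OB([C@H]1C[C@H]2C[C@@H]([C@@H]1C)C2(C)C)[C@H]1C[C@H]2C[C@@H]([C@@H]1C)C2(C)C)[C@]1(C)[C@@H]2C(=O)[C@H]1[C@@H](O[Si](C(C)C)(C(C)C)C(C)C)C[C@H]2C | intermediate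
19 | (1R,2S,4R,5R,7R)-7-[(R)-1-hydroxybut-3-en-1-yl]-4,7-dimethyl-2-(triisopropylsilyloxy)bicyclo[3.1.1]heptan-6-one | C=CC[C@@H](O)[C@]1(C)[C@@H]2C(=O)[C@H]1[C@@H](O[Si](C(C)C)(C(C)C)C(C)C)C[C@H]2C | intermediate
20 | methacrylate ester of 19 | C=CC[C@@H](OC(=O)C(C)=C)[C@]1(C)[C@@H]2C(=O)[C@H]1[C@@H](O[Si](C(C)C)(C(C)C)C(C)C)C[C@H]2C | intermediate
21 | (R)-6-[(1R,2S,4R,5R,7R)-4,7-dimethyl-6-oxo-2-(triisopropylsilyloxy)bicyclo[3.1.1]heptan-7-yl]-3-methyl-5,6-dihydro-2H-pyran-2-one | CC1=CC[C@@H](OC1=O)[C@]2(C)[C@@H]3C(=O)[C@H]2[C@@H](O[Si](C(C)C)(C(C)C)C(C)C)C[C@H]3C | intermediate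
22 | monovalent copper enolate of the saturated lactone (C6=C14 enolate) | [Cu]OC1=C(C)CC[C@@H](O1)[C@]2(C)[C@@H]3C(=O)[C@H]2[C@@H](O[Si](C(C)C)(C(C)C)C(C)C)C[C@H]3C | intermediate
23 | (1S)-5-hydroxy-1-(triisopropylsilyloxy)longipinan-14,9-olide | O=C4[C@@]1(C)CC[C@@H](O4)[C@]2(C)[C@@H]3[C@@]1(O)[C@H]2[C@@H](O[Si](C(C)C)(C(C)C)C(C)C)C[C@H]3C | intermediate
24 | methyl oxalate of 23 (at O-5) | O=C4[C@@]1(C)CC[C@@H](O4)[C@]2(C)[C@@H]3[C@@]1(OC(=O)C(=O)OC)[C@H]2[C@@H](O[Si](C(C)C)(C(C)C)C(C)C)C[C@H]3C | intermediate
25 | (1S)-1-(triisopropylsilyloxy)longipinan-14,9-olide | O=C4[C@@]1(C)CC[C@@H](O4)[C@]2(C)[C@@H]3[C@H]1[C@H]2[C@@H](O[Si](C(C)C)(C(C)C)C(C)C)C[C@H]3C | intermediate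
26 | (1S)-1-(triisopropylsilyloxy)longipinane-9,14-diol | OC[C@@]1(C)CC[C@@H](O)[C@]2(C)[C@@H]3[C@H]1[C@H]2[C@@H](O[Si](C(C)C)(C(C)C)C(C)C)C[C@H]3C | intermediate
27 | (1S)-9,14-bis(angeloyloxy)-1-(triisopropylsilyloxy)longipinane | C/C=C(/C)C(=O)OC[C@@]1(C)CC[C@@H](OC(=O)/C(C)=C\C)[C@]2(C)[C@@H]3[C@H]1[C@H]2[C@@H](O[Si](C(C)C)(C(C)C)C(C)C)C[C@H]3C | intermediate
28 | (1S)-9,14-bis(angeloyloxy)longipinan-1-ol | C/C=C(/C)C(=O)OC[C@@]1(C)CC[C@@H](OC(=O)/C(C)=C\C)[C@]2(C)[C@@H]3[C@H]1[C@H]2[C@@H](O)C[C@H]3C | intermediate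
29 | 9,14-bis(angeloyloxy)longipinan-1-one (CNP0276938.1) | C/C=C(/C)C(=O)OC[C@@]1(C)CC[C@@H](OC(=O)/C(C)=C\C)[C@]2(C)[C@@H]3[C@H]1[C@H]2C(=O)C[C@H]3C | target

**Step count and risks**
Total: 20 steps. Longest linear sequence: 19 steps (steps 1, 2 and 4 to 20).

Most likely to fail, first: step 14. The conjugate reduction of the trisubstituted α-methyl lactone alkene may be slow, so that hydride reaches the strained ketone first, or the crowded copper aldolate may revert by retro-aldol and end as the simply reduced lactone. The fallback sets out from 21 and separates the two events. Hydrogenation (H2, Pd/C, EtOAc) should give the saturated lactone F1 as both C6 epimers. LiN(SiMe3)2 in THF at −78 °C then removes the only acidic hydrogen of the molecule, so both epimers converge on one lithium enolate, whose aldol closure onto C5 is steered by the same lactone tether. Quenching with AcOH at −78 °C brings the route back at 23.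

Second: step 8. The alkene carries two allylic silyloxy groups, so attack on the keteniminium ion may be slow, and the carbocation-like intermediate may be diverted (hydride shift from the CH2OTBS carbon, loss of alkene geometry) before the ring closes. The fallback sets out from 11 and uses a concerted chloroketene cycloaddition instead. LiOH (THF/H2O) should give the acid F2. Its dianion (LiN(i-Pr)2, 2.2 equiv) with CCl4 should give the α-chloro acid F3, and (COCl)2 the α-chloro acid chloride F4. Et3N in refluxing toluene should generate the chloroketene F5 (not isolated), which closes in the same bridged mode to the bridgehead-chlorinated cyclobutanone F6. Bu3SnH/AIBN removes the chlorine and the route is rejoined at 15.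

Third: step 15. Acylation of the tertiary alcohol, flanked by the quaternary C6 and by the C3 methyl and C1 silyloxy groups on the same face, may not take place, or the amine base may open the seven-membered ring by retro-aldol. The fallback sets out from 23 and acylates the preformed alkoxide at low temperature instead: KN(SiMe3)2 in THF at −78 °C followed by PhOC(S)Cl should give the O-phenyl thionocarbonate F7. Barton–McCombie reduction (Bu3SnH, AIBN, toluene, 100 °C) then returns the route at 25.

**Further compounds**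
F1 | step 14 | saturated lactone from 21 (both C6 epimers) | CC1CC[C@@H](OC1=O)[C@]2(C)[C@@H]3C(=O)[C@H]2[C@@H](O[Si](C(C)C)(C(C)C)C(C)C)C[C@H]3C
F2 | step 8 | (3R,5S,E)-8-(tert-butyldimethylsilyloxy)-3,7-dimethyl-5-(triisopropylsilyloxy)oct-6-enoic acid | OC(=O)C[C@H](C)C[C@H](O[Si](C(C)C)(C(C)C)C(C)C)/C=C(\C)CO[Si](C)(C)C(C)(C)C
F3 | step 8 | 2-chloro derivative of F2 (both C2 epimers) | OC(=O)C(Cl)[C@H](C)C[C@H](O[Si](C(C)C)(C(C)C)C(C)C)/C=C(\C)CO[Si](C)(C)C(C)(C)C
F4 | step 8 | acid chloride of F3 | ClC(=O)C(Cl)[C@H](C)C[C@H](O[Si](C(C)C)(C(C)C)C(C)C)/C=C(\C)CO[Si](C)(C)C(C)(C)C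
F5 | step 8 | chloroketene from F4 (not isolated) | O=C=C(Cl)[C@H](C)C[C@H](O[Si](C(C)C)(C(C)C)C(C)C)/C=C(\C)CO[Si](C)(C)C(C)(C)C
F6 | step 8 | 5-chloro derivative of 15 (chlorine on the bridgehead next to C4) | CC(C)(C)[Si](C)(C)OC[C@]1(C)[C@]2(Cl)C(=O)[C@H]1[C@@H](O[Si](C(C)C)(C(C)C)C(C)C)C[C@H]2C
F7 | step 15 | O-phenyl thionocarbonate of 23 (at O-5) | O=C4[C@@]1(C)CC[C@@H](O4)[C@]2(C)[C@@H]3[C@@]1(OC(=S)Oc5ccccc5)[C@H]2[C@@H](O[Si](C(C)C)(C(C)C)C(C)C)C[C@H]3C
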